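The data are calculated with made-up constants; scatter was added.

Read the second exchange as a clock running on free incoming ligand, and count the ligand it spends as a correction.

the same everywhere: starting complex 0.045 M

| run | incoming ligand | leaving ligand | remark | time |
|---|---|---|---|---|
| midnight | 0.079 M | 0.045 M | run made earlier |  |
| noon | 0.15 M | 0.045 M | run made earlier |  |
| teal | 0.0675 M | 0.0450 M |  | 2.0 h |
| red | 0.112 M | 0.0450 M |  | 2.0 h |

| run | time / min | complex with one exchanged / % |
|---|---|---|
| midnight | 15.0 | 73 |
| midnight | 30.0 | 76 |
| midnight | 50.0 | 71 |
| midnight | 60.0 | 70 |
| noon | 8.00 | 72 |
| noon | 20.0 | 67 |
| noon | 40.0 | 45 |
| noon | 60.0 | 37 |

(readings scatter by 1.5 percentage points)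

- which of these holds the largest part of the starting complex at the end of teal (complex with one exchanged / complex with two exchanged / starting complex)
- which of these holds the largest part of the starting complex at the end of red (complex with one exchanged / complex with two exchanged / starting complex)
- how much complex with one exchanged is there at the end of red, in percent of the starting complex charged



This reckoning takes the first exchange as done from the start and sets the way back aside, so that complex with one exchanged decays in pseudo-first-order fashion at any fixed [incoming ligand]. In noon it reads 67% at 20.0 min and 37% at 60.0 min, and the ligand balance puts free [incoming ligand] near 0.0834 M between them. These scattered readings give 0.178 /M/min, the ligand clock: the fall in the logarithm of complex with one exchanged per minute, per unit of free [incoming ligand].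

Red has two extremes. With [incoming ligand] held at its spare level after the first exchange, 0.0670 M, the clock leaves 23.9% of complex with one exchanged. Held instead at its level after both exchanges, 0.0220 M, it leaves 62.5%. In this reckoning the level starts at the top and sinks, so red lies between. Subtracting half the ligand spent in the first extreme gives a mean of 0.0499 M and 34.5%, so this reckoning puts complex with two exchanged ahead in red. Teal's top extreme leaves 61.8%, so it puts complex with one exchanged ahead there.

The forecast names complex with one exchanged as largest in teal and complex with one exchanged in red, with 55% of it in red: "Two hours gets close to that balance". It parts from this reckoning on red.

The largest part is complex with one exchanged in teal and complex with two exchanged in red, with 31.6% of complex with one exchanged in red.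

    complex with one exchanged + incoming ligand ⇌ leaving ligand + complex with two exchanged (K = 0.318, k = 0.220 /M/min)
    starting complex + incoming ligand ⇌ leaving ligand + complex with one exchanged (K = 0.850, k = 4.20 /M/min)
    leaving ligand → by-product carried off (k = 0.305 /min)

Red ends with 0.826% of its own charge of leaving ligand, 0.120 M of by-product carried off, and complex with one exchanged 2.9 percentage points below the reckoning. The neighbour flask is red charged with 0.018 M of starting complex. Its spare ligand is 0.0940 M, and the top extreme keeps 13.4%. The spending correction lowers the mean level to 0.0862 M, and the clock 0.178 /M/min then gives 15.9%. The neighbour flask ends with 12.6% of complex with one exchanged.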